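## The problem

The target 11 is 3,3',4,4',5,5'-hexabromo-1H,1'H-2,2'-bipyrrole: two identical pyrrole rings (ring A and ring A') joined through C2–C2', both nitrogen atoms free, and every other ring carbon brominated. It has no stereocentre, and the C2–C2' axis between two five-membered rings is not expected to be configurationally stable. Nothing stereochemical therefore has to be controlled, and any stereocentre that appears on the way is transient and directs nothing. The real questions are how the inter-ring bond is made and how six C–Br bonds are introduced without damage to them or to the rings. A late metal-mediated C2–C2' coupling is awkward, because the C–Br bonds next to the reacting carbon are themselves open to zerovalent palladium and to halogen–metal exchange. N–H pyrroles, and above all unsubstituted 2,2'-bipyrrole, are electron-rich and sensitive to acid and air, whereas C–Br bonds tolerate acid, mild base and electrophiles but not reductants or organolithium reagents. The twofold symmetry invites a two-directional construction. The enabling feature is that in each ring C2 carries N1 and the inter-ring bond and is flanked by the brominated C3. N1 and Br thus sit on neighbouring sp2 carbons as they would after an anti aminobromination of an alkyne, so C3–C2–C2'–C3' can be read as a 1,3-diyne. C4 can then carry a hydroxyl group whose loss supplies the aromatic oxidation level, and C5 is the methylene that ties nitrogen to the chain.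

## Retrosynthesis

**11 ⇒ 10.** The four C–Br bonds at C4, C5, C4' and C5' are cut. These are the positions an N–H pyrrole brominates readily. Removing all six bromines instead would lead to the parent bipyrrole, the most oxidisable substrate, and would give up the two halogens that ring construction can deliver. Precursor 10, 3,3'-dibromo-1H,1'H-2,2'-bipyrrole, keeps only the bromines flanking the inter-ring bond. The forward reaction is a fourfold electrophilic substitution in which every remaining C–H is replaced, so it raises no regiochemical question and needs only a mild bromonium source at low temperature.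

**10 ⇒ 9.** The two N–H bonds are traced back to N–S bonds in 3,3'-dibromo-1,1'-ditosyl-2,2'-bipyrrole 9. A sulfonyl group is preferred to a carbamate because a carbamate carbonyl oxygen could compete as the nucleophile in a halocyclisation, whereas a sulfonamide offers only nitrogen. The sulfonyl group also makes the N–H acidic enough to be lost after ring closure and shields the new pyrrole from the brominating agent and from acid. The forward reaction is an alkaline N–S cleavage that must leave the C–Br bonds untouched.

**9 ⇒ 7 (key disconnection).** In both rings N1–C2 and C3–Br are cut, and water is formally added back across C4–C5. This gives the acyclic, halogen-free, symmetric diyne 7, N,N'-(2,7-dihydroxyocta-3,5-diyne-1,8-diyl)bis(4-methylbenzenesulfonamide). Its C4–C5 bond is the future C2–C2' bond, C3/C6 become the brominated C3/C3', the carbinols C2/C7 become C4/C4', and the methylenes C1/C8 become C5/C5'. The neighbouring cut, C2–C2' between two preformed 3-bromopyrroles, would demand metalation or coupling next to C–Br and is kept only as a reserve. The forward reaction must perform two 5-endo-dig anti aminobrominations and two dehydrations. Because dehydration erases the carbinol centres, 7 may be a diastereomer mixture.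

**7 ⇒ 6.** The central C(sp)–C(sp) bond is cut to two molecules of the terminal alkyne 6, N-(2-hydroxybut-3-yn-1-yl)-4-methylbenzenesulfonamide. Since both halves are identical, an oxidative homocoupling suffices and no differentiated partners are needed. The precursor is half the size. The forward reaction only has to tolerate a free secondary alcohol and a sulfonamide N–H.

**6 ⇒ 4 + 5.** The carbinol–alkyne bond is cut to the aldehyde 4, 4-methyl-N-(2-oxoethyl)benzenesulfonamide, and ethynylmagnesium bromide 5. The alternative of adding a butadiyne dianion twice to 4 would reach 7 directly but requires handling butadiyne. Monoaddition of a commercial Grignard reagent followed by dimerisation is safer. The forward reaction is a 1,2-addition in the presence of an acidic N–H and is run with excess reagent.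

**4 ⇒ 3 ⇒ 1 + 2.** The aldehyde is traced back to its dimethyl acetal 3, N-(2,2-dimethoxyethyl)-4-methylbenzenesulfonamide, because α-sulfonamido aldehydes do not store well. The N–S bond of 3 is cut to aminoacetaldehyde dimethyl acetal 1 and 4-methylbenzenesulfonyl chloride 2, both bulk chemicals.

## Roads not taken

**Alternative 1:** Both rings are cut at N1–C5 and C3–C4, leaving the C2–C2' bond in a vicinal dioxime.
- **Forward step:** dimethylglyoxime A1 and two molecules of acetylene A2 react in KOH/dimethyl sulfoxide. Each oxime is O-vinylated, a [3,3]-shift forms C3–C4, and cyclodehydration closes N1–C5, giving 1H,1'H-2,2'-bipyrrole A3 (twofold Trofimov reaction). Sixfold bromination of A3 would then give 11.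
- **Merits:** two operations from commodity chemicals, no protecting group, no transition metal.
- **Weak points:** a vicinal dioxime in hot superbase can cyclodehydrate to a five-membered N–O–N heterocycle instead of being vinylated. The second annulation must occur on an oxime already conjugated to a pyrrole. Excess A2 tends to N-vinylate the product, which adds a devinylation step. A2 under pressure in hot KOH/dimethyl sulfoxide calls for special equipment. The route also passes through A3, the most oxidisable member of the series, and puts all six brominations on it.
- **Comparison:** if the double annulation were efficient, this road would be clearly shorter, and the chosen plan cannot match it in step count. The chosen plan offers ambient-pressure steps with isolable intermediates and a ring closure that delivers the aromatic oxidation level and two halogens at once. Its nitrogen atoms stay deactivated until the penultimate step, so the parent bipyrrole is never handled. Positional control of the C3 bromines is not strictly needed for a perbrominated target, but it comes free and would matter for partly brominated congeners.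

**Alternative 2:** Both rings are cut at C3=C4.
- **Forward step:** the tetraene A4, a bis(N-allyl sulfonamide) of a hexa-1,5-diene-3,4-diamine, undergoes double ring-closing metathesis with second-generation Grubbs catalyst (H2IMes)(PCy3)Cl2Ru=CHPh. Each N-allyl group closes onto the vinyl group on its own carbon, giving the bis(2,5-dihydropyrrole) A5 and releasing only a volatile C2 olefin.
- **Merits:** ring-closing metathesis of N-sulfonyl diallylamine-type dienes is among the most dependable ring closures, and the diastereomer mixture is of no consequence.
- **Weak points:** A5 is at the wrong oxidation level. Both rings must be dehydrogenated, or sulfinate eliminated by base, before A3 is reached, and all six bromines are then still missing. A4 itself needs a vicinal diamine synthesis, sulfonylation and N-allylation, about as many steps as the approach to 7. A ruthenium catalyst is required.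
- **Comparison:** the metathesis is more certain than the key step chosen here. Against that, the chosen plan needs no redox adjustment, because dehydration of the carbinols supplies aromaticity, and it does not end at the sensitive A3.

**Alternative 3:** Both rings are cut at N1–C5.
- **Forward step:** the bis(homopropargyl sulfonamide) A6 undergoes twofold 5-endo-dig hydroamination with (Ph3P)AuCl and AgOSO2CF3 (cationic monovalent gold). Each nitrogen adds to its terminal alkyne carbon, giving the bis(2,3-dihydropyrrole) A7.
- **Merits:** A6 should be quickly available by double propargylation of a C2 bis-imine, the cyclisation is an atom-economic isomerisation, and 5-endo-dig hydroamination of homopropargyl sulfonamides is a known reaction type.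
- **Weak points:** propargyl versus allenyl regiochemistry in making A6. The cyclic N-sulfonyl enamines in A7 are acid-sensitive. As in Alternative 2, four hydrogens or two sulfinates must still be removed to reach A3, and then six bromines added. Precious-metal catalysts are needed.
- **Comparison:** length is similar and the key step has closer precedent than the chosen one. The chosen plan sets against this that ring closure, oxidation level and the C3 halogens come from one metal-free operation.

Key step: step 5

## Route

Assumption: 6, 7 and 8 are carried as racemic or diastereomeric mixtures, since their carbinol centres vanish in step 5 and the target has no stereogenic element.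

Step 1
Reactants: 1 aminoacetaldehyde dimethyl acetal (2,2-dimethoxyethan-1-amine); 2 4-methylbenzenesulfonyl chloride
Product: 3 N-(2,2-dimethoxyethyl)-4-methylbenzenesulfonamide
Conditions: Et3N, CH2Cl2, 0 °C to rt
Reagents that add atoms: none
Why: N-sulfonylation of a primary amine with a sulfonyl chloride, Et3N taking up HCl; the acetal is inert to these basic conditions.

Step 2
Reactants: 3 N-(2,2-dimethoxyethyl)-4-methylbenzenesulfonamide
Product: 4 4-methyl-N-(2-oxoethyl)benzenesulfonamide
Conditions: 2 M aq. HCl, acetone, 45 °C; crude aldehyde used at once
Reagents that add atoms: water, O
Why: Acid-catalysed acetal hydrolysis through the oxocarbenium ion; the sulfonamide is stable to dilute acid. The aldehyde is taken on without storage because α-sulfonamido aldehydes self-condense.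

Step 3
Reactants: 4 4-methyl-N-(2-oxoethyl)benzenesulfonamide; 5 ethynylmagnesium bromide
Product: 6 N-(2-hydroxybut-3-yn-1-yl)-4-methylbenzenesulfonamide (racemic)
Conditions: 5 (3 equiv), THF, −78 to 0 °C, inverse addition; aq. NH4Cl
Reagents that add atoms: none
Why: 1,2-addition of an alkynyl Grignard reagent to an aldehyde; the first equivalent deprotonates the sulfonamide and the excess adds to C=O. The carbinol centre forms as a racemate, which is acceptable because step 5 removes it.

Step 4
Reactants: 6 N-(2-hydroxybut-3-yn-1-yl)-4-methylbenzenesulfonamide (two molecules)
Product: 7 N,N'-(2,7-dihydroxyocta-3,5-diyne-1,8-diyl)bis(4-methylbenzenesulfonamide), mixture of meso and racemic diastereomers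
Conditions: CuCl (10 mol %), TMEDA (20 mol %), O2 (1 atm), acetone, rt
Reagents that add atoms: none
Why: Glaser–Hay oxidative homocoupling of a terminal alkyne through copper acetylides with O2 as terminal oxidant; free propargylic hydroxyl and sulfonamide N–H groups are tolerated. The two carbinol centres combine statistically, and both diastereomers converge in step 5.

Step 5
Reactants: 7 N,N'-(2,7-dihydroxyocta-3,5-diyne-1,8-diyl)bis(4-methylbenzenesulfonamide)
Product: 9 3,3'-dibromo-1,1'-ditosyl-1H,1'H-2,2'-bipyrrole, via bis(4-bromo-3-hydroxy-2,3-dihydropyrrole) 8 (not isolated)
Conditions: NBS (2.1 equiv), MeCN, 0 °C to rt, dark; then TsOH·H2O (20 mol %), rt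
Reagents that add atoms: N-bromosuccinimide, O=C1CCC(=O)N1Br
Why: Proposed new method: NBS should transfer Br+ to each alkyne of 7 to give a bridged bromirenium ion, which the sulfonamide nitrogen, held two atoms from the outer alkyne carbon, opens anti at the inner carbon, forming N1–C2 and C3–Br while the succinimide anion takes up the N–H proton, so that neither external base nor bromide is present. Both rings close in the 5-endo-dig mode, the first giving a 2-alkynyl bromo-enesulfonamide and the second, by the same sequence on the remaining alkyne, giving the bis(bromohydroxydihydropyrrole) 8. The closest known reaction types are the iodine-mediated 5-endo-dig cyclisation–dehydration of 1-sulfonamidoalk-3-yn-2-ols to 3-iodopyrroles and twofold electrophilic cyclisations of 1,4-diaryl-1,3-diynes bearing ortho heteroatom nucleophiles; new here is a bromonium source acting twice on a non-aromatic conjugated diyne diol. The step needs 5-endo closure to beat 4-exo closure, and nitrogen capture to beat dibromination, bromo-enone formation of the Meyer–Schuster type and alcohol oxidation. The two-atom tether would make the 4-exo product a strained alkylidene azetidine, the inner alkyne carbon carries positive charge best (it is conjugated with the second alkyne and, in the second closure, with the enesulfonamide), and the absence of bromide and water removes the partners for the side reactions. Added TsOH·H2O then ionises each allylic C–OH of 8 to a cation stabilised by the sulfonamide nitrogen, which loses the neighbouring CH2 proton, so two dehydrations aromatise both rings. No lasting stereocentre is formed and the two carbinol centres of 7 are destroyed, which is why the diastereomer mixture can be used. The N-sulfonyl groups keep the new pyrroles deactivated enough to survive NBS and acid.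

Step 6
Reactants: 9 3,3'-dibromo-1,1'-ditosyl-1H,1'H-2,2'-bipyrrole
Product: 10 3,3'-dibromo-1H,1'H-2,2'-bipyrrole
Conditions: 5 M aq. NaOH, MeOH/THF, 60 °C, argon; neutral work-up, crude product used at once
Reagents that add atoms: none
Why: Alkaline cleavage of N-sulfonylpyrroles: hydroxide attacks sulfur and the 3-bromopyrrolide leaves, while C–Br bonds on the electron-rich ring are inert to hydroxide. Exclusion of air and immediate use limit oxidation of 10.

Step 7
Reactants: 10 3,3'-dibromo-1H,1'H-2,2'-bipyrrole
Product: 11 3,3',4,4',5,5'-hexabromo-1H,1'H-2,2'-bipyrrole
Conditions: NBS (4.2 equiv), THF, −78 to 0 °C, dark; aq. Na2S2O3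
Reagents that add atoms: N-bromosuccinimide, O=C1CCC(=O)N1Br
Why: Electrophilic aromatic bromination of an N–H pyrrole with NBS, at the α-positions C5/C5' first and the β-positions C4/C4' next. Every remaining C–H is replaced, so no regiochemical control is needed, and each bromine introduced makes the ring less prone to oxidation.

## Compound list

1 | 2,2-dimethoxyethan-1-amine (aminoacetaldehyde dimethyl acetal) | COC(CN)OC | starting material
2 | 4-methylbenzenesulfonyl chloride | Cc1ccc(cc1)S(Cl)(=O)=O | starting material
3 | N-(2,2-dimethoxyethyl)-4-methylbenzenesulfonamide | COC(CNS(=O)(=O)c1ccc(C)cc1)OC | intermediate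
4 | 4-methyl-N-(2-oxoethyl)benzenesulfonamide | O=CCNS(=O)(=O)c1ccc(C)cc1 | intermediate
5 | ethynylmagnesium bromide | C#C[Mg]Br | starting material
6 | N-(2-hydroxybut-3-yn-1-yl)-4-methylbenzenesulfonamide, racemic | C#CC(O)CNS(=O)(=O)c1ccc(C)cc1 | intermediate
7 | N,N'-(2,7-dihydroxyocta-3,5-diyne-1,8-diyl)bis(4-methylbenzenesulfonamide), meso and racemic diastereomers | Cc1ccc(cc1)S(=O)(=O)NCC(O)C#CC#CC(O)CNS(=O)(=O)c1ccc(C)cc1 | intermediate
8 | 4,4'-dibromo-1,1'-ditosyl-2,2',3,3'-tetrahydro-1H,1'H-5,5'-bipyrrole-3,3'-diol, diastereomer mixture | Cc1ccc(cc1)S(=O)(=O)N1CC(O)C(Br)=C1C1=C(Br)C(O)CN1S(=O)(=O)c1ccc(C)cc1 | intermediate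
9 | 3,3'-dibromo-1,1'-ditosyl-1H,1'H-2,2'-bipyrrole | Cc1ccc(cc1)S(=O)(=O)n1ccc(Br)c1-c1c(Br)ccn1S(=O)(=O)c1ccc(C)cc1 | intermediate
10 | 3,3'-dibromo-1H,1'H-2,2'-bipyrrole | Brc1cc[nH]c1-c1[nH]ccc1Br | intermediate
11 | 3,3',4,4',5,5'-hexabromo-1H,1'H-2,2'-bipyrrole | Brc1[nH]c(-c2[nH]c(Br)c(Br)c2Br)c(Br)c1Br | target

Total step count: 7. Longest linear sequence: 7 steps (1 to 11).

## Least certain steps

**Step 5 (key step).** Bromonium transfer to the electron-poor conjugated diyne may be slow. The reaction could then stall after one ring closure, or the propargylic alcohols could be oxidised or undergo halogenative rearrangement before nitrogen capture. The fallback uses known chemistry, builds the rings first and makes C2–C2' last. It sets out from 2 and comes back at 9. Commercial pyrrole is N-sulfonylated with 2 (NaH, THF, 0 °C) to 1-tosyl-1H-pyrrole F1. Bromination with Br2 in AcOH at reflux gives the thermodynamically preferred 3-bromo-1-tosyl-1H-pyrrole F2. Lithiation of F2 at C2, between the sulfonylated nitrogen and bromine, with LDA (LiN(iPr)2) in THF at −78 °C, followed by oxidative homocoupling with CuCl2, joins the two C2 carbons to give 9.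

**Step 3.** Deprotonation of the acidic N–H and enolisation or self-condensation of the sensitive aldehyde 4 can outrun addition to the carbonyl group. The fallback forms the C–C bond on a carbamate-protected aldehyde and introduces the sulfonyl group afterwards. It sets out from 5 and comes back at 6. Reagent 5 (2.5 equiv, THF, −78 to 0 °C) is added to commercial tert-butyl (2-oxoethyl)carbamate to give tert-butyl (2-hydroxybut-3-yn-1-yl)carbamate F3. HCl in dioxane removes the carbamate to give 1-aminobut-3-yn-2-ol hydrochloride F4. Selective N-sulfonylation with 2 (Et3N, CH2Cl2, 0 °C) gives 6.

**Step 6.** Cleavage of the second, shielded sulfonamide may be incomplete, and the electron-rich product may degrade by oxidation or acid during hot alkaline treatment and isolation. The fallback reverses the order of the last two operations. It sets out from 9 and comes back at 11. Exhaustive bromination of the oxidation-resistant 9 with excess Br2 in AcOH at 80 °C gives 3,3',4,4',5,5'-hexabromo-1,1'-ditosyl-1H,1'H-2,2'-bipyrrole F5. Any premature loss of a sulfonyl group there only speeds the bromination. Aqueous NaOH in THF at rt then removes both sulfonyl groups from F5, whose perbrominated pyrrolide is a much better leaving group, to give 11.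

**Step 7.** Oxidative coupling or oligomerisation through the free α-positions C5/C5' may compete with substitution, or bromination may stop short and give mixtures of partly brominated products. The fallback blocks the α-positions before nitrogen is unmasked. It sets out from 9 and comes back at 11. Twofold α-lithiation of 9 (LDA, THF, −78 °C) and quenching with 1,2-dibromo-1,1,2,2-tetrachloroethane gives 3,3',5,5'-tetrabromo-1,1'-ditosyl-1H,1'H-2,2'-bipyrrole F6. Cleavage with aq. NaOH in MeOH/THF gives 3,3',5,5'-tetrabromo-1H,1'H-2,2'-bipyrrole F7. F7 has no free α-position, and NBS (2.1 equiv, THF, 0 °C) brominates it at C4/C4' to give 11.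

## Further compounds

F1 | step 5 | 1-tosyl-1H-pyrrole | Cc1ccc(cc1)S(=O)(=O)n1cccc1
F2 | step 5 | 3-bromo-1-tosyl-1H-pyrrole | Cc1ccc(cc1)S(=O)(=O)n1ccc(Br)c1
F3 | step 3 | tert-butyl (2-hydroxybut-3-yn-1-yl)carbamate, racemic | CC(C)(C)OC(=O)NCC(O)C#C
F4 | step 3 | 1-aminobut-3-yn-2-ol hydrochloride, racemic | Cl.NCC(O)C#C
F5 | step 6 | 3,3',4,4',5,5'-hexabromo-1,1'-ditosyl-1H,1'H-2,2'-bipyrrole | Cc1ccc(cc1)S(=O)(=O)n1c(Br)c(Br)c(Br)c1-c1c(Br)c(Br)c(Br)n1S(=O)(=O)c1ccc(C)cc1
F6 | step 7 | 3,3',5,5'-tetrabromo-1,1'-ditosyl-1H,1'H-2,2'-bipyrrole | Cc1ccc(cc1)S(=O)(=O)n1c(Br)cc(Br)c1-c1c(Br)cc(Br)n1S(=O)(=O)c1ccc(C)cc1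
F7 | step 7 | 3,3',5,5'-tetrabromo-1H,1'H-2,2'-bipyrrole | Brc1cc(Br)c(-c2[nH]c(Br)cc2Br)[nH]1
A1 | alternative 1 | dimethylglyoxime, (2E,3E)-butane-2,3-dione dioxime | C/C(=N\O)/C(C)=N/O
A2 | alternative 1 | acetylene | C#C
A3 | alternative 1 | 1H,1'H-2,2'-bipyrrole | c1cc([nH]c1)-c1ccc[nH]1
A4 | alternative 2 | N,N'-(hexa-1,5-diene-3,4-diyl)bis(N-allyl-4-methylbenzenesulfonamide), diastereomer mixture | C=CCN(C(C=C)C(C=C)N(CC=C)S(=O)(=O)c1ccc(C)cc1)S(=O)(=O)c1ccc(C)cc1
A5 | alternative 2 | 1,1'-ditosyl-2,2',5,5'-tetrahydro-1H,1'H-2,2'-bipyrrole, diastereomer mixture | Cc1ccc(cc1)S(=O)(=O)N1CC=CC1C1C=CCN1S(=O)(=O)c1ccc(C)cc1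
A6 | alternative 3 | N,N'-(octa-1,7-diyne-4,5-diyl)bis(4-methylbenzenesulfonamide), diastereomer mixture | C#CCC(NS(=O)(=O)c1ccc(C)cc1)C(CC#C)NS(=O)(=O)c1ccc(C)cc1
A7 | alternative 3 | 1,1'-ditosyl-2,2',3,3'-tetrahydro-1H,1'H-2,2'-bipyrrole, diastereomer mixture | Cc1ccc(cc1)S(=O)(=O)N1C=CCC1C1CC=CN1S(=O)(=O)c1ccc(C)cc1
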